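The heptadecyl chain on C2 of the dihydropyranone ring is disconnected between C9' and C10' (chain carbons counted outward from C2). Because this methylene–methylene bond carries no functionality, it is forged as an olefin: cross-metathesis of the terminal vinyl group of (S)-5,7-bis(benzyloxy)-2-(dec-9-enyl)-6,8-dimethylchroman-4-one with non-1-ene, followed in the same flask by Pd/C hydrogenation, which saturates the new C9'=C10' bond and frees both phenols. The precursor arises from C-methylated phloroacetophenone and undec-10-enoyl chloride via a chromone whose C2=C3 bond is reduced enantioselectively by copper hydride, setting C2.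

Key step: step 5

Remark (assumption): the (R)-configured bisphosphine in step 4 is taken to deliver hydride to the chromone face that gives (S)-C2; the sense would be checked on the first batch and the antipodal ligand used if it is opposite.
Remark: compound 10 is drawn as its E isomer; the Z isomer formed alongside converges on hydrogenation.

Step 1
Reactants: 1 2',4',6'-trihydroxyacetophenone
Product: 2 2',4',6'-trihydroxy-3',5'-dimethylacetophenone
Conditions: MeI (2.1 equiv), NaOMe (3 equiv), MeOH, 0 °C → reflux
Reagents that add atoms: iodomethane, CI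
Why: Nuclear C-methylation of a phloroglucinol polyphenolate: in methanol the ambident phenoxide of 1 reacts with iodomethane at C3' and C5', the only ring C–H positions, and holding MeI near two equivalents limits geminal over-methylation to dearomatised cyclohexadienones.

Step 2
Reactants: 2 2',4',6'-trihydroxy-3',5'-dimethylacetophenone
Product: 3 1-[4,6-bis(benzyloxy)-2-hydroxy-3,5-dimethylphenyl]ethan-1-one
Conditions: BnBr (2.1 equiv), K2CO3 (2.2 equiv), DMF, rt
Reagents that add atoms: benzyl bromide, BrCc1ccccc1
Why: Williamson ether synthesis with site control by hydrogen bonding: the 4'-OH and one of the two equivalent ortho-OH groups are benzylated, after which the remaining ortho-OH is chelated to the acetyl carbonyl and is the least nucleophilic oxygen, so the reaction should stop at the bis-ether.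

Step 3
Reactants: 3 1-[4,6-bis(benzyloxy)-2-hydroxy-3,5-dimethylphenyl]ethan-1-one; 4 undec-10-enoyl chloride
Product: 6 5,7-bis(benzyloxy)-2-(dec-9-en-1-yl)-6,8-dimethyl-4H-chromen-4-one, via β-diketone 5 (not isolated)
Conditions: LiHMDS (3.1 equiv), THF, −78 °C; then 4 (1.05 equiv), −78 °C → rt; aq. NH4Cl; crude 5, conc. HCl (cat.), MeOH–THF, 50 °C
Reagents that add atoms: none
Why: Baker–Venkataraman-type diketone synthesis by direct C-acylation: the lithium phenoxide–enolate dianion of 3 attacks the acid chloride at the enolate carbon, the third equivalent of base deprotonates the diketone as it forms, and acid then closes the pyranone ring (phenol oxygen onto the side-chain ketone, 6-exo-trig hemiketal, loss of water) to give the chromone.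

Step 4
Reactants: 6 5,7-bis(benzyloxy)-2-(dec-9-en-1-yl)-6,8-dimethyl-4H-chromen-4-one
Product: 8 (S)-5,7-bis(benzyloxy)-2-(dec-9-en-1-yl)-6,8-dimethylchroman-4-one, via silyl enol ether 7 (not isolated)
Conditions: Cu(OAc)2 (5 mol%), (R)-DTBM-SEGPHOS (5.5 mol%), (EtO)2MeSiH (1.5 equiv), toluene, −20 → 0 °C; then 1 M HCl, THF, 0 °C
Reagents that add atoms: none
Why: Copper hydride-catalysed asymmetric conjugate reduction (1,4-hydrosilylation) of a chromone: L*CuH delivers hydride to C2, the β-carbon of the vinylogous ester, on the enantiotopic face selected by the C2-symmetric bisphosphine (creating the (S) centre), the copper enolate is silylated to 7, which shields C4 from 1,2-reduction and is hydrolysed on mild acidic work-up, and the isolated vinyl group should not be hydrocuprated at low temperature without a proton source.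

Step 5
Reactants: 8 (S)-5,7-bis(benzyloxy)-2-(dec-9-en-1-yl)-6,8-dimethylchroman-4-one; 9 non-1-ene
Product: 11 (S)-2-heptadecyl-5,7-dihydroxy-6,8-dimethylchroman-4-one, via olefin 10 (not isolated)
Conditions: 9 (5 equiv), Hoveyda–Grubbs II (3 mol%), 1,4-benzoquinone (10 mol%), CH2Cl2, 40 °C, argon purge; then EtOAc–MeOH, 10% Pd/C, H2 (1 atm), rt
Reagents that add atoms: none
Why: Olefin cross-metathesis (Chauvin mechanism: [2+2] cycloaddition and cycloreversion through ruthenacyclobutanes, driven by loss of ethylene) joins the internal vinyl carbon C9' of 8 to the internal vinyl carbon of non-1-ene, creating the C9'=C10' bond that becomes the C9'–C10' single bond on hydrogenation. The closest known reaction type is the cross-metathesis of two unhindered terminal (type I) olefins followed by heterogeneous hydrogenation and O-benzyl hydrogenolysis on Pd/C. No ring is closed and no stereocentre is created: C2 is remote and untouched under the neutral conditions, and the E/Z mixture of 10 is erased when the double bond is saturated. The step needs cross- over homo-coupling and fidelity of chain length; the first is secured by the excess of the cheap partner 9 (both homodimers remain metathesis-active and are funnelled to the cross product), the second by the chelated Hoveyda-type catalyst and benzoquinone, which suppress Ru–H double-bond migration. Chemoselectivity is inherent because the vinyl group is the only olefin in 8, and the ketone, aryl ethers and benzyl groups do not engage the carbene. In the second stage Pd/C and H2 saturate the olefin and cleave both benzyl ethers, while the C4 ketone, conjugated to the electron-rich ring and hydrogen-bonded to O5–H once that is free, should resist reduction.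

Compound list
1 | 2',4',6'-trihydroxyacetophenone | CC(=O)c1c(O)cc(O)cc1O | starting material
2 | 2',4',6'-trihydroxy-3',5'-dimethylacetophenone | CC(=O)c1c(O)c(C)c(O)c(C)c1O | intermediate
3 | 1-[4,6-bis(benzyloxy)-2-hydroxy-3,5-dimethylphenyl]ethan-1-one | CC(=O)c1c(O)c(C)c(OCc2ccccc2)c(C)c1OCc1ccccc1 | intermediate
4 | undec-10-enoyl chloride | C=CCCCCCCCCC(=O)Cl | starting material
5 | 1-[4,6-bis(benzyloxy)-2-hydroxy-3,5-dimethylphenyl]tridec-12-ene-1,3-dione | C=CCCCCCCCCC(=O)CC(=O)c1c(O)c(C)c(OCc2ccccc2)c(C)c1OCc1ccccc1 | intermediate (not isolated)
6 | 5,7-bis(benzyloxy)-2-(dec-9-en-1-yl)-6,8-dimethyl-4H-chromen-4-one | C=CCCCCCCCCC1=CC(=O)c2c(OCc3ccccc3)c(C)c(OCc3ccccc3)c(C)c2O1 | intermediate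
7 | (S)-5,7-bis(benzyloxy)-2-(dec-9-en-1-yl)-4-{[diethoxy(methyl)silyl]oxy}-6,8-dimethyl-2H-chromene | C=CCCCCCCCC[C@H]1C=C(O[Si](C)(OCC)OCC)c2c(OCc3ccccc3)c(C)c(OCc3ccccc3)c(C)c2O1 | intermediate (not isolated)
8 | (S)-5,7-bis(benzyloxy)-2-(dec-9-en-1-yl)-6,8-dimethylchroman-4-one | C=CCCCCCCCC[C@H]1CC(=O)c2c(OCc3ccccc3)c(C)c(OCc3ccccc3)c(C)c2O1 | intermediate
9 | non-1-ene | C=CCCCCCCC | starting material
10 | (S,E)-5,7-bis(benzyloxy)-2-(heptadec-9-en-1-yl)-6,8-dimethylchroman-4-one | CCCCCCC/C=C/CCCCCCCC[C@H]1CC(=O)c2c(OCc3ccccc3)c(C)c(OCc3ccccc3)c(C)c2O1 | intermediate (not isolated)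
11 | (S)-2-heptadecyl-5,7-dihydroxy-6,8-dimethylchroman-4-one | CCCCCCCCCCCCCCCCC[C@H]1CC(=O)c2c(O)c(C)c(O)c(C)c2O1 | target

Total step count: 5
Longest linear sequence: 5 steps (1 → 2 → 3 → 6 → 8 → 11)

Steps most likely to fail

Step 5. Ruthenium hydride species may migrate the terminal double bond before or after metathesis, which would give chain-length homologues that are hard to separate. Self-metathesis of 8 may also compete, and ruthenium residues may slow the hydrogenolysis. The fallback replaces metathesis by carbonyl olefination at the same bond. It sets out from 8: oxidative cleavage of the vinyl group (OsO4 cat., NaIO4, 2,6-lutidine, dioxane–water) should give (S)-9-[5,7-bis(benzyloxy)-6,8-dimethyl-4-oxochroman-2-yl]nonanal F1. Wittig reaction of F1 with the ylide from octyltriphenylphosphonium bromide and NaHMDS (THF, −78 °C, aldehyde in slight excess so that no free ylide remains to enolise the ketone) should give (S,Z)-5,7-bis(benzyloxy)-2-(heptadec-9-en-1-yl)-6,8-dimethylchroman-4-one F2 with an exactly defined chain length. Hydrogenation over Pd/C (H2, EtOAc–MeOH) then saturates the olefin and removes the benzyl groups, coming back to the route at 11.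

Step 4. Facial discrimination in hydride delivery to the electron-rich, 5-benzyloxy-substituted chromone may be insufficient or of the opposite sense. Competing 1,2-reduction or hydrocupration of the vinyl group may also erode the yield. The fallback sets C2 by C–C instead of C–H bond formation and sets out from 3. Condensation with N,N-dimethylformamide dimethyl acetal (toluene, 100 °C) should give (E)-1-[4,6-bis(benzyloxy)-2-hydroxy-3,5-dimethylphenyl]-3-(dimethylamino)prop-2-en-1-one F3. Acid (conc. HCl, CH2Cl2, rt) should cyclise it to 5,7-bis(benzyloxy)-6,8-dimethyl-4H-chromen-4-one F4. Copper-catalysed enantioselective conjugate addition of dec-9-enylmagnesium bromide (CuBr·SMe2, Josiphos-type ferrocenyl diphosphine, CH2Cl2, −78 °C, NH4Cl quench), with the ligand antipode chosen for (S), then comes back to the route at 8.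

Step 3. The excess amide base may convert the enolisable acid chloride into a ketene, or acylation may occur on oxygen instead of carbon. The acid stage may also partly cleave the peri benzyl ether. The fallback separates O-acylation from C–C bond formation and sets out from 3. O-acylation with 4 (K2CO3, acetone, rt) should give 2-acetyl-3,5-bis(benzyloxy)-4,6-dimethylphenyl undec-10-enoate F5. KOtBu in THF (0 °C → rt) should then trigger the Baker–Venkataraman 1,5-acyl shift (intramolecular Claisen condensation of the ketone enolate onto the aryl ester) and come back to the route at 5, which is cyclised to 6 with TsOH (cat.) in toluene at 80 °C.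

Further compounds
F1 | step 5 | (S)-9-[5,7-bis(benzyloxy)-6,8-dimethyl-4-oxochroman-2-yl]nonanal | O=CCCCCCCCC[C@H]1CC(=O)c2c(OCc3ccccc3)c(C)c(OCc3ccccc3)c(C)c2O1
F2 | step 5 | (S,Z)-5,7-bis(benzyloxy)-2-(heptadec-9-en-1-yl)-6,8-dimethylchroman-4-one | CCCCCCC/C=C\CCCCCCCC[C@H]1CC(=O)c2c(OCc3ccccc3)c(C)c(OCc3ccccc3)c(C)c2O1
F3 | step 4 | (E)-1-[4,6-bis(benzyloxy)-2-hydroxy-3,5-dimethylphenyl]-3-(dimethylamino)prop-2-en-1-one | CN(C)/C=C/C(=O)c1c(O)c(C)c(OCc2ccccc2)c(C)c1OCc1ccccc1
F4 | step 4 | 5,7-bis(benzyloxy)-6,8-dimethyl-4H-chromen-4-one | O=C1C=COc2c(C)c(OCc3ccccc3)c(C)c(OCc3ccccc3)c12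
F5 | step 3 | 2-acetyl-3,5-bis(benzyloxy)-4,6-dimethylphenyl undec-10-enoate | C=CCCCCCCCCC(=O)Oc1c(C)c(OCc2ccccc2)c(C)c(OCc2ccccc2)c1C(C)=O
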